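**Strategy**

The γ-lactone is opened at its alkyl C–O bond: the ring oxygen O-1 is joined last to C-5, the ring carbon that bears the 2-methylprop-1-enyl group. C-5 is the secondary terminus of a 1,1-dimethylallyl unit, so the precursor needs no stereocentre there. It is an open-chain (Z)-2-alkylidene-3-hydroxy carboxylate carrying an achiral (E)-CH=CH–CMe2–OBz arm. Zerovalent palladium ionises this tertiary allylic benzoate and the carboxylate closes the ring 5-exo. One operation forms the C–O bond, the C-5 stereocentre (trans to the C-4 hydroxyl, through a face-equilibrating π-allyl complex) and the trisubstituted alkene, and releases the unprotected target.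

Key step: step 9

Remark: atoms are numbered as in the parent geranylgeraniol chain (C-1 = CH2OH terminus, C-8 = side-chain carbinol, C-10=C-11 = exocyclic alkene, C-19 = lactone carbonyl, C-12 = ring carbinol, C-13 = ring O–CH, C-14=C-15 = isobutenyl alkene); the catalyst antipodes in steps 2 and 6 are assumed from the usual transition-state models and would be confirmed by Mosher ester analysis, the other antipode being used if the sense proves opposite.

**Route**

Step 1
Reactants: 1 geranyl acetate
Product: 2 (2E,6E)-3,7-dimethyl-8-oxoocta-2,6-dien-1-yl acetate (8-oxogeranyl acetate)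
Conditions: SeO2 (1.1 equiv), 95% EtOH, reflux
Reagents that add atoms: selenium dioxide, O=[Se]=O
Why: Riley allylic oxidation (ene reaction, then [2,3]-sigmatropic shift) attacks the (E)-methyl group of the electron-rich terminal gem-dimethyl alkene, the alkene next to the acetate being deactivated, and stoichiometric oxidant in hot ethanol should carry the allylic alcohol on to the (E)-enal.

Step 2
Reactants: 2 8-oxogeranyl acetate; 3 allenylboronic acid pinacol ester
Product: 4 (2E,6E,8R)-8-hydroxy-3,7-dimethylundeca-2,6-dien-10-yn-1-yl acetate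
Conditions: (R)-TRIP (10 mol%), 4 Å MS, toluene, 0 °C to rt; aqueous work-up
Reagents that add atoms: none
Why: Chiral phosphoric acid-catalysed propargylboration proceeds through a closed six-membered SE2' transition state that gives only the homopropargylic alcohol, and the catalyst-bound boronate selects the aldehyde face that should set 8R.

Step 3
Reactants: 4 homopropargylic alcohol
Product: 5 (2E,6E,8R)-3,7-dimethylundeca-2,6-dien-10-yne-1,8-diyl diacetate
Conditions: Ac2O, pyridine, DMAP (cat.), CH2Cl2, 0 °C to rt
Reagents that add atoms: acetic anhydride, CC(=O)OC(C)=O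
Why: DMAP-catalysed acylation masks the C-8 hydroxyl so that only the later C-12 hydroxyl directs the hydrostannation and C-8–O cannot trap the acylpalladium species, and the acetate is removed in the final pot without a separate deprotection.

Step 4
Reactants: 6 2-methylbut-3-en-2-ol
Product: 7 2-methylbut-3-en-2-yl benzoate
Conditions: BzCl, pyridine, DMAP (cat.), CH2Cl2, 40 °C
Reagents that add atoms: benzoyl chloride, O=C(Cl)c1ccccc1
Why: Nucleophilic (DMAP) catalysis allows benzoylation of the tertiary allylic alcohol, giving a latent leaving group that resists hydroxide on the time scale of acetate cleavage.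

Step 5
Reactants: 7 2-methylbut-3-en-2-yl benzoate; 8 (E)-crotonaldehyde (excess)
Product: 9 (3E)-2-methyl-5-oxopent-3-en-2-yl benzoate
Conditions: second-generation Hoveyda–Grubbs catalyst (5 mol%), CH2Cl2, 40 °C
Reagents that add atoms: none
Why: Olefin cross-metathesis between a hindered terminal alkene that does not homodimerise and an electron-poor partner in excess should give the (E)-enal under thermodynamic control with loss of propene.

Step 6
Reactants: 5 diacetate alkyne; 9 enal benzoate
Product: 10 (3E,5R,9R,10E,14E)-9,16-diacetoxy-5-hydroxy-2,10,14-trimethylhexadeca-3,10,14-trien-6-yn-2-yl benzoate (the C-11 alkyne carbon joined to the new C-12 carbinol, 12R)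
Conditions: (S,S)-ProPhenol (10 mol%), Me2Zn, Ph3PO (20 mol%), toluene, 0 °C; NH4Cl work-up
Reagents that add atoms: none
Why: Dinuclear zinc–ProPhenol-catalysed asymmetric alkynylation adds the alkynylzinc formed from 5 in 1,2-fashion to the enal held in the chiral pocket, setting the C-12 carbinol by catalyst control, while the esters are inert to organozinc reagents.

Step 7
Reactants: 10 propargylic alcohol
Product: 11 (3E,5R,6Z,9R,10E,14E)-9,16-diacetoxy-5-hydroxy-2,10,14-trimethyl-6-(tributylstannyl)hexadeca-3,6,10,14-tetraen-2-yl benzoate (tin on C-11, H on C-10, C-9 cis to tin)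
Conditions: [Cp*RuCl]4 (1.5 mol%), Bu3SnH, CH2Cl2, rt
Reagents that add atoms: tributyltin hydride, CCCC[SnH](CCCC)CCCC
Why: In the ruthenium-catalysed trans-hydrostannation, hydrogen bonding of the propargylic hydroxyl to the Ru–Cl unit steers tin to the proximal alkyne carbon and hydrogen is delivered anti, which fixes the trisubstituted alkene geometry.

Step 8
Reactants: 11 alkenylstannane
Product: 12 methyl (2Z,5R,6E,10E)-5,12-diacetoxy-2-[(1R,2E)-4-(benzoyloxy)-1-hydroxy-4-methylpent-2-en-1-yl]-6,10-dimethyldodeca-2,6,10-trienoate
Conditions: Pd(OAc)2 (10 mol%), Ph3As (20 mol%), 1,4-benzoquinone, CF3CO2H, CO (1 atm), MeOH, rt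
Reagents that add atoms: carbon monoxide, [C-]#[O+]; methanol, CO
Why: Hydroxyl-assisted oxidative methoxycarbonylation of the alkenylstannane (transmetalation to divalent palladium, CO insertion, methanolysis, reoxidation by benzoquinone) replaces tin by CO2Me with retention, so the ester ends cis to C-9 as the target requires.

Step 9
Reactants: 12 methyl ester
Product: 14 (3Z,4S,5R)-4-hydroxy-3-[(3R,4E,8E)-3,10-dihydroxy-4,8-dimethyldeca-4,8-dien-1-ylidene]-5-(2-methylprop-1-en-1-yl)oxolan-2-one (target), via lithium carboxylate 13 (not isolated)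
Conditions: LiOH·H2O (3.05 equiv), THF/H2O, 0 °C to rt; then Pd(PPh3)4 (5 mol%), rt to 40 °C
Reagents that add atoms: lithium hydroxide, [Li+].[OH-]
Why: Hydroxide first cleaves both acetates and the methyl ester, the hindered tertiary benzoate being far slower, to give carboxylate 13; Pd(PPh3)4 then ionises the only remaining allylic ester to a 1,1-dimethyl-3-alkyl π-allylpalladium cation, and the tethered carboxylate attacks its secondary terminus C-13 anti to the metal, forming the O–C-13 bond. The closest known reaction type is the Tsuji–Trost allylic substitution with a carboxylate nucleophile (palladium-catalysed allylic lactonisation). The five-membered ring closes in the 5-exo mode (SN2'-type attack at the proximal allyl terminus), the 7-endo attack at the CMe2 terminus being disfavoured by ring size and substitution. The new stereocentre C-13 is controlled by the C-12 carbinol: the two π-allyl faces can interconvert through the η1 form at the symmetric CMe2 terminus and the product allylic lactone can re-ionise, so the closure should funnel to the more stable 4,5-trans lactone (13R). The step needs chemoselective ionisation (every other allylic C–O bond is by then a free alcohol, which zerovalent palladium does not ionise), attack at the secondary terminus, and the carboxylate as the only competent nucleophile (the neutral hydroxyls would give strained or large rings).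

**Compound list**

1 | geranyl acetate, (2E)-3,7-dimethylocta-2,6-dien-1-yl acetate | CC(C)=CCC/C(C)=C/COC(C)=O | starting material
2 | (2E,6E)-3,7-dimethyl-8-oxoocta-2,6-dien-1-yl acetate | O=C/C(C)=C/CC/C(C)=C/COC(C)=O | intermediate
3 | allenylboronic acid pinacol ester, 4,4,5,5-tetramethyl-2-(propa-1,2-dien-1-yl)-1,3,2-dioxaborolane | C=C=CB1OC(C)(C)C(C)(C)O1 | starting material
4 | (2E,6E,8R)-8-hydroxy-3,7-dimethylundeca-2,6-dien-10-yn-1-yl acetate | C#CC[C@@H](O)/C(C)=C/CC/C(C)=C/COC(C)=O | intermediate
5 | (2E,6E,8R)-3,7-dimethylundeca-2,6-dien-10-yne-1,8-diyl diacetate | C#CC[C@@H](OC(C)=O)/C(C)=C/CC/C(C)=C/COC(C)=O | intermediate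
6 | 2-methylbut-3-en-2-ol | C=CC(C)(C)O | starting material
7 | 2-methylbut-3-en-2-yl benzoate | C=CC(C)(C)OC(=O)c1ccccc1 | intermediate
8 | (E)-crotonaldehyde | C/C=C/C=O | starting material
9 | (3E)-2-methyl-5-oxopent-3-en-2-yl benzoate | O=C/C=C/C(C)(C)OC(=O)c1ccccc1 | intermediate
10 | (3E,5R,9R,10E,14E)-9,16-diacetoxy-5-hydroxy-2,10,14-trimethylhexadeca-3,10,14-trien-6-yn-2-yl benzoate | O=C(OC(C)(C)/C=C/[C@@H](O)C#CC[C@@H](OC(C)=O)/C(C)=C/CC/C(C)=C/COC(C)=O)c1ccccc1 | intermediate
11 | (3E,5R,6Z,9R,10E,14E)-9,16-diacetoxy-5-hydroxy-2,10,14-trimethyl-6-(tributylstannyl)hexadeca-3,6,10,14-tetraen-2-yl benzoate | O=C(OC(C)(C)/C=C/[C@@H](O)/C([Sn](CCCC)(CCCC)CCCC)=C/C[C@@H](OC(C)=O)/C(C)=C/CC/C(C)=C/COC(C)=O)c1ccccc1 | intermediate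
12 | methyl (2Z,5R,6E,10E)-5,12-diacetoxy-2-[(1R,2E)-4-(benzoyloxy)-1-hydroxy-4-methylpent-2-en-1-yl]-6,10-dimethyldodeca-2,6,10-trienoate | O=C(OC(C)(C)/C=C/[C@@H](O)/C(C(=O)OC)=C/C[C@@H](OC(C)=O)/C(C)=C/CC/C(C)=C/COC(C)=O)c1ccccc1 | intermediate
13 | lithium (2Z,5R,6E,10E)-2-[(1R,2E)-4-(benzoyloxy)-1-hydroxy-4-methylpent-2-en-1-yl]-5,12-dihydroxy-6,10-dimethyldodeca-2,6,10-trienoate | [Li+].O=C(OC(C)(C)/C=C/[C@@H](O)/C(C([O-])=O)=C/C[C@@H](O)/C(C)=C/CC/C(C)=C/CO)c1ccccc1 | intermediate
14 | (3Z,4S,5R)-4-hydroxy-3-[(3R,4E,8E)-3,10-dihydroxy-4,8-dimethyldeca-4,8-dien-1-ylidene]-5-(2-methylprop-1-en-1-yl)oxolan-2-one | CC(C)=C[C@H]1OC(=O)/C(=C\C[C@@H](O)/C(C)=C/CC/C(C)=C/CO)[C@@H]1O | target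

**Step count and risks**

Total step count: 9. Longest linear sequence: 7 (steps 1, 2, 3, 6, 7, 8, 9).

Steps most likely to fail:

1. Step 9. Facial discrimination in the attack of the carboxylate on the π-allyl complex may be incomplete, giving a cis/trans mixture at C-13. Hydroxide may also erode the benzoate before ionisation, and a drift to lower pH may close the six-membered lactone instead. The fallback sets out from 12. K2CO3 in MeOH at 0 °C removes both acetates, and the freed C-8 hydroxyl transesterifies the methyl ester (a trace of PPTS in CH2Cl2 completes the closure) to the isolable six-membered lactone F1, which parks the acid as a temporary ring and is purified. F1 is opened with exactly one equivalent of LiOH in THF/H2O to the same carboxylate 13. Ring contraction is then run with Pd2(dba)3·CHCl3 and the DACH-phenyl Trost ligand, the matched antipode being found by screening both, so that the ligand and not only C-12 selects the allyl face. The fallback returns to the route at 14.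

2. Step 8. Protodestannation by CF3CO2H may outrun transmetalation, and the doubly allylic C-12 carbinol may solvolyse in acidic methanol. The fallback sets out from 11. Iododestannation (I2, CH2Cl2, 0 °C) gives, with retention, the alkenyl iodide F2. Acid-free alkoxycarbonylation (PdCl2(PPh3)2, CO 1 atm, Et3N, MeOH, 40 °C) follows, in which oxidative addition of zerovalent palladium into the C–I bond is expected to be faster than ionisation of the hindered allylic esters. The fallback returns to the route at 12.

3. Step 6. Facial selectivity of the alkynylzinc addition to the γ-oxygenated enal may be insufficient, or conversion low with the elaborate alkyne. The fallback sets out from 5 and 9. Addition without chiral control (Me2Zn, racemic ProPhenol, toluene) gives the C-12 epimeric alcohol mixture F3. MnO2 in CH2Cl2 oxidises it to the alkynyl alkenyl ketone F4. Reduction with (R)-Me-CBS oxazaborolidine and catecholborane at −78 °C, with the alkenyl arm as the large and the alkynyl arm as the small group, should then give the 12R carbinol. The fallback returns to the route at 10.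

**Further compounds**

F1 | step 9 | (3E,5R)-5-hydroxy-5-{(6R)-6-[(2E,6E)-8-hydroxy-6-methylocta-2,6-dien-2-yl]-2-oxo-5,6-dihydro-2H-pyran-3-yl}-2-methylpent-3-en-2-yl benzoate | O=C(OC(C)(C)/C=C/[C@@H](O)C1=CC[C@H](/C(C)=C/CC/C(C)=C/CO)OC1=O)c1ccccc1
F2 | step 8 | (3E,5R,6Z,9R,10E,14E)-9,16-diacetoxy-5-hydroxy-6-iodo-2,10,14-trimethylhexadeca-3,6,10,14-tetraen-2-yl benzoate | O=C(OC(C)(C)/C=C/[C@@H](O)/C(I)=C/C[C@@H](OC(C)=O)/C(C)=C/CC/C(C)=C/COC(C)=O)c1ccccc1
F3 | step 6 | (3E,9R,10E,14E)-9,16-diacetoxy-5-hydroxy-2,10,14-trimethylhexadeca-3,10,14-trien-6-yn-2-yl benzoate, mixture of C-5 epimers | O=C(OC(C)(C)/C=C/C(O)C#CC[C@@H](OC(C)=O)/C(C)=C/CC/C(C)=C/COC(C)=O)c1ccccc1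
F4 | step 6 | (3E,9R,10E,14E)-9,16-diacetoxy-2,10,14-trimethyl-5-oxohexadeca-3,10,14-trien-6-yn-2-yl benzoate | O=C(OC(C)(C)/C=C/C(=O)C#CC[C@@H](OC(C)=O)/C(C)=C/CC/C(C)=C/COC(C)=O)c1ccccc1
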